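**Retrosynthetic overview**

- The strategy rests on the oxygen-bearing bridgehead C1, which lies five atoms (C1–C5–C4–O3–C2) from the guaiacyl-bearing benzylic ether carbon C2. Ring A (C1, C2, O3, C4, C5) is therefore cut at C1–C2, giving a ring B ketone (C1=O in ring C5–C6–O7–C8–C1) with an arylmethyl ether on the C4 arm, the substrate of a Norrish–Yang δ-hydrogen abstraction and cyclization.
- Ring B is cut at O7–C8 to a β-hydroxy α-diazoketone (carbenoid O–H insertion); C8 comes from diazomethane.
- C5 and C6 come from an anti Fráter–Seebach alkylation of an (S)-β-hydroxy ester (asymmetric hydrogenation) with an arylmethyl chloromethyl ether that delivers C4, O3, C2 and the protected guaiacyl ring.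
- Ring order: ring B first (step 9), ring A second (step 10); acetylation of the bridgehead alcohol and debenzylation of the phenol finish the route.

Key step: step 10

Remark: lignan numbering of the 3,7-dioxabicyclo[3.3.0]octane is used (C1 acetoxy bridgehead, C2 guaiacyl-bearing, O3, C4, C5 bridgehead CH, C6 veratryl-bearing, O7, C8); the target is read as the (1S,2R,5R,6S) isomer, cis-fused with both aryl groups exo.

**Route**

Step 1
Reactants: 1 4-(benzyloxy)-3-methoxybenzyl alcohol
Product: 2 4-(benzyloxy)-3-methoxybenzyl methylthiomethyl ether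
Conditions: NaH, ClCH2SMe, NaI (cat.), DME, 0 °C to rt
Reagents that add atoms: chloromethyl methyl sulfide, CSCCl
Why: Williamson O-alkylation of the deprotonated benzylic alcohol by the iodide-activated α-chloro sulfide should give the O,S-acetal, with no stereocentre involved.

Step 2
Reactants: 2 4-(benzyloxy)-3-methoxybenzyl methylthiomethyl ether
Product: 3 4-(benzyloxy)-3-methoxybenzyl chloromethyl ether
Conditions: SO2Cl2, CH2Cl2, −78 °C, short; evaporate cold, use crude at once
Reagents that add atoms: sulfuryl chloride, O=S(=O)(Cl)Cl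
Why: Chlorinolysis of a methylthiomethyl ether (chlorination at sulfur, then loss of MeSCl from the chlorosulfonium) is the standard way to an alkoxymethyl chloride, and the low temperature should spare the electron-rich ring.

Step 3
Reactants: 4 ethyl 3-(3,4-dimethoxyphenyl)-3-oxopropanoate
Product: 5 ethyl (S)-3-(3,4-dimethoxyphenyl)-3-hydroxypropanoate
Conditions: H2 (50 atm), RuCl2[(R)-BINAP] (cat.), EtOH, 50 °C
Reagents that add atoms: none
Why: Noyori asymmetric hydrogenation of a β-keto ester, in which ester chelation to ruthenium fixes the ketone face; (R)-BINAP is expected to give the (S) aryl carbinol (the same facial sense that gives (R)-3-hydroxybutanoate, the descriptor changing with the aryl priority), which sets C6.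

Step 4
Reactants: 5 ethyl (S)-3-(3,4-dimethoxyphenyl)-3-hydroxypropanoate, 3 4-(benzyloxy)-3-methoxybenzyl chloromethyl ether
Product: 7 ethyl (2R,3S)-2-({[4-(benzyloxy)-3-methoxybenzyl]oxy}methyl)-3-(3,4-dimethoxyphenyl)-3-hydroxypropanoate, via dilithium alkoxide–enolate 6 (not isolated)
Conditions: LiN(iPr)2 (2.2 equiv), THF, −78 to −20 °C; then 3 (freshly made), DMPU, −78 to −40 °C; aq. NH4Cl
Reagents that add atoms: none
Why: Fráter–Seebach alkylation, in which the six-membered lithium chelate of the alkoxide–enolate is attacked by the reactive alkoxymethyl chloride on the face opposite the aryl group, should give the anti product and so set C5 as R relative to the (S) carbinol.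

Step 5
Reactants: 7 ethyl (2R,3S)-2-({[4-(benzyloxy)-3-methoxybenzyl]oxy}methyl)-3-(3,4-dimethoxyphenyl)-3-hydroxypropanoate
Product: 8 ethyl (2R,3S)-2-({[4-(benzyloxy)-3-methoxybenzyl]oxy}methyl)-3-[(tert-butyldimethylsilyl)oxy]-3-(3,4-dimethoxyphenyl)propanoate
Conditions: TBSOTf, 2,6-lutidine, CH2Cl2, −78 to 0 °C
Reagents that add atoms: tert-butyldimethylsilyl triflate, CC(C)(C)[Si](C)(C)OS(=O)(=O)C(F)(F)F
Why: Silylation of the hindered secondary carbinol under non-acidic conditions masks it, so that the carboxyl activation of step 7 cannot acylate or lactonise it.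

Step 6
Reactants: 8 ethyl (2R,3S)-2-({[4-(benzyloxy)-3-methoxybenzyl]oxy}methyl)-3-[(tert-butyldimethylsilyl)oxy]-3-(3,4-dimethoxyphenyl)propanoate
Product: 9 (2R,3S)-2-({[4-(benzyloxy)-3-methoxybenzyl]oxy}methyl)-3-[(tert-butyldimethylsilyl)oxy]-3-(3,4-dimethoxyphenyl)propanoic acid
Conditions: LiOH·H2O, THF/MeOH/H2O, 40 °C; then 0.5 M HCl to pH 4 at 0 °C
Reagents that add atoms: lithium hydroxide, [Li+].[OH-]
Why: Ester saponification, which the silyl and benzyl ethers tolerate; once formed, the carboxylate resists enolisation, which should protect C5.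

Step 7
Reactants: 9 (2R,3S)-2-({[4-(benzyloxy)-3-methoxybenzyl]oxy}methyl)-3-[(tert-butyldimethylsilyl)oxy]-3-(3,4-dimethoxyphenyl)propanoic acid
Product: 11 (3R,4S)-3-({[4-(benzyloxy)-3-methoxybenzyl]oxy}methyl)-4-[(tert-butyldimethylsilyl)oxy]-1-diazo-4-(3,4-dimethoxyphenyl)butan-2-one, via mixed isobutyl carbonic anhydride 10 (not isolated)
Conditions: iBuOCOCl, N-methylmorpholine, THF, −20 °C; then CH2N2 (excess), Et2O, −20 to 0 °C
Reagents that add atoms: diazomethane, C=[N+]=[N-]; isobutyl chloroformate, CC(C)COC(=O)Cl (its atoms stay only in intermediate 10)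
Why: Acylation of diazomethane by a mixed carbonic anhydride (the first half of an Arndt–Eistert sequence) brings in C8 under neutral, cold conditions that leave the ethers and the α-stereocentre untouched.

Step 8
Reactants: 11 (3R,4S)-3-({[4-(benzyloxy)-3-methoxybenzyl]oxy}methyl)-4-[(tert-butyldimethylsilyl)oxy]-1-diazo-4-(3,4-dimethoxyphenyl)butan-2-one
Product: 12 (3R,4S)-3-({[4-(benzyloxy)-3-methoxybenzyl]oxy}methyl)-1-diazo-4-(3,4-dimethoxyphenyl)-4-hydroxybutan-2-one
Conditions: Bu4NF/AcOH (1:1), THF, 0 °C to rt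
Reagents that add atoms: none
Why: Fluoride desilylation buffered with acetic acid should free the carbinol without base-induced retro-aldol cleavage, C5 epimerisation or β-elimination of the C4 ether, and the diazoketone tolerates this medium.

Step 9
Reactants: 12 (3R,4S)-3-({[4-(benzyloxy)-3-methoxybenzyl]oxy}methyl)-1-diazo-4-(3,4-dimethoxyphenyl)-4-hydroxybutan-2-one
Product: 13 (4R,5S)-4-({[4-(benzyloxy)-3-methoxybenzyl]oxy}methyl)-5-(3,4-dimethoxyphenyl)dihydrofuran-3(2H)-one
Conditions: Rh2(OAc)4 (1–2 mol%), CH2Cl2, rt, slow addition at high dilution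
Reagents that add atoms: none
Why: Intramolecular rhodium-carbenoid O–H insertion of a hydroxy diazoketone closes the five-membered ring B (O7–C8 bond) faster than aromatic cycloaddition or ether ylide formation; no stereocentre is touched, and the trans ketone carried over from step 4 is also the more stable arrangement at the now enolisable C5.

Step 10
Reactants: 13 (4R,5S)-4-({[4-(benzyloxy)-3-methoxybenzyl]oxy}methyl)-5-(3,4-dimethoxyphenyl)dihydrofuran-3(2H)-one
Product: 15 (1S,2R,5R,6S)-2-[4-(benzyloxy)-3-methoxyphenyl]-6-(3,4-dimethoxyphenyl)-3,7-dioxabicyclo[3.3.0]octan-1-ol, via 1,5-biradical 14 (not isolated)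
Conditions: hν (medium-pressure Hg lamp, Pyrex, λ > 300 nm), degassed benzene (about 0.005 M), rt, stop at partial conversion
Reagents that add atoms: none
Why: n→π* excitation of the C1 carbonyl leads to 1,6-hydrogen transfer from C2 to the carbonyl oxygen through a seven-membered transition state, and the C1 ketyl/C2 α-alkoxybenzyl 1,5-biradical 14 collapses by radical–radical coupling; the closest known reaction type is the Norrish–Yang photocyclization of β-alkoxy ketones to tetrahydrofuran-3-ols, tetrahydrofuran-3-ones with arylmethoxymethyl side chains included. Ring A (C1–C2–O3–C4–C5) is closed by this biradical recombination, a five-membered closure that forms the C1–C2 bond and completes the 3,7-dioxabicyclo[3.3.0]octane. C1 is controlled by the existing C5 centre, because the three-atom C4–O3–C2 tether can reach C1 only from the face on which it stands, so only the cis ring fusion is possible. C2 is controlled in the coupling by the aryl group taking the convex (exo) side of the forming bicycle, away from ring B; this is also the thermodynamic arrangement, so any endo epimer can be equilibrated at the benzylic ether carbon with a trace of acid. The step needs site selectivity for the C2–H and selective excitation of the ketone: the side-chain γ position is the oxygen O3, the C6–H inside ring B cannot reach the carbonyl oxygen, the C2–H is doubly activated (benzylic and α to oxygen), and the Pyrex cut-off leaves the alkoxyarene chromophores largely unexcited. α-Cleavage of the cyclic ketone and quenching by the electron-rich rings are the competing channels and are limited by dilution, degassing and partial conversion.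

Step 11
Reactants: 15 (1S,2R,5R,6S)-2-[4-(benzyloxy)-3-methoxyphenyl]-6-(3,4-dimethoxyphenyl)-3,7-dioxabicyclo[3.3.0]octan-1-ol
Product: 16 (1S,2R,5R,6S)-2-[4-(benzyloxy)-3-methoxyphenyl]-6-(3,4-dimethoxyphenyl)-3,7-dioxabicyclo[3.3.0]octan-1-yl acetate
Conditions: Ac2O, DMAP, Et3N, CH2Cl2, rt to 40 °C
Reagents that add atoms: acetic anhydride, CC(=O)OC(C)=O
Why: DMAP-catalysed acylation through the N-acetylpyridinium ion should esterify the tertiary bridgehead alcohol, the only free hydroxyl while the phenol is still benzylated; no stereocentre is affected.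

Step 12
Reactants: 16 (1S,2R,5R,6S)-2-[4-(benzyloxy)-3-methoxyphenyl]-6-(3,4-dimethoxyphenyl)-3,7-dioxabicyclo[3.3.0]octan-1-yl acetate
Product: 17 (1S,2R,5R,6S)-6-(3,4-dimethoxyphenyl)-2-(4-hydroxy-3-methoxyphenyl)-3,7-dioxabicyclo[3.3.0]octan-1-yl acetate (CNP0107105.1)
Conditions: H2 (1 atm), 10% Pd/C, EtOAc, rt, stopped as soon as 16 is consumed
Reagents that add atoms: none
Why: Hydrogenolysis of the aryl benzyl ether is much faster than cleavage of the hindered cyclic benzylic ethers at C2 and C6 in a non-acidic solvent, so a brief reaction should free the phenol and leave the acetate and the furofuran intact.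

**Compound list**

1 | 4-(benzyloxy)-3-methoxybenzyl alcohol | COc1cc(CO)ccc1OCc1ccccc1 | starting material
2 | 4-(benzyloxy)-3-methoxybenzyl methylthiomethyl ether | COc1cc(COCSC)ccc1OCc1ccccc1 | intermediate
3 | 4-(benzyloxy)-3-methoxybenzyl chloromethyl ether | COc1cc(COCCl)ccc1OCc1ccccc1 | intermediate
4 | ethyl 3-(3,4-dimethoxyphenyl)-3-oxopropanoate | CCOC(=O)CC(=O)c1ccc(OC)c(OC)c1 | starting material
5 | ethyl (S)-3-(3,4-dimethoxyphenyl)-3-hydroxypropanoate | CCOC(=O)C[C@@H](c1ccc(OC)c(OC)c1)O | intermediate
6 | dilithium alkoxide–enolate of 5 (chelated, not isolated) | CCO/C([O-])=C/[C@@H](c1ccc(OC)c(OC)c1)[O-].[Li+].[Li+] | intermediate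
7 | ethyl (2R,3S)-2-({[4-(benzyloxy)-3-methoxybenzyl]oxy}methyl)-3-(3,4-dimethoxyphenyl)-3-hydroxypropanoate | COc1cc(COC[C@@H](C(=O)OCC)[C@@H](c2ccc(OC)c(OC)c2)O)ccc1OCc1ccccc1 | intermediate
8 | tert-butyldimethylsilyl ether of 7 | COc1cc(COC[C@@H](C(=O)OCC)[C@@H](c2ccc(OC)c(OC)c2)O[Si](C)(C)C(C)(C)C)ccc1OCc1ccccc1 | intermediate
9 | (2R,3S)-2-({[4-(benzyloxy)-3-methoxybenzyl]oxy}methyl)-3-[(tert-butyldimethylsilyl)oxy]-3-(3,4-dimethoxyphenyl)propanoic acid | COc1cc(COC[C@@H](C(=O)O)[C@@H](c2ccc(OC)c(OC)c2)O[Si](C)(C)C(C)(C)C)ccc1OCc1ccccc1 | intermediate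
10 | mixed isobutyl carbonic anhydride of 9 (not isolated) | COc1cc(COC[C@@H](C(=O)OC(=O)OCC(C)C)[C@@H](c2ccc(OC)c(OC)c2)O[Si](C)(C)C(C)(C)C)ccc1OCc1ccccc1 | intermediate
11 | (3R,4S)-3-({[4-(benzyloxy)-3-methoxybenzyl]oxy}methyl)-4-[(tert-butyldimethylsilyl)oxy]-1-diazo-4-(3,4-dimethoxyphenyl)butan-2-one | COc1cc(COC[C@@H](C(=O)C=[N+]=[N-])[C@@H](c2ccc(OC)c(OC)c2)O[Si](C)(C)C(C)(C)C)ccc1OCc1ccccc1 | intermediate
12 | (3R,4S)-3-({[4-(benzyloxy)-3-methoxybenzyl]oxy}methyl)-1-diazo-4-(3,4-dimethoxyphenyl)-4-hydroxybutan-2-one | COc1cc(COC[C@@H](C(=O)C=[N+]=[N-])[C@@H](c2ccc(OC)c(OC)c2)O)ccc1OCc1ccccc1 | intermediate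
13 | (4R,5S)-4-({[4-(benzyloxy)-3-methoxybenzyl]oxy}methyl)-5-(3,4-dimethoxyphenyl)dihydrofuran-3(2H)-one | COc1cc(COC[C@@H]2[C@@H](c3ccc(OC)c(OC)c3)OCC2=O)ccc1OCc1ccccc1 | intermediate
14 | 1,5-biradical (C1 ketyl, C2 α-alkoxybenzyl radical; not isolated) | COc1cc([CH]OC[C@@H]2[C@@H](c3ccc(OC)c(OC)c3)OC[C]2O)ccc1OCc1ccccc1 | intermediate
15 | (1S,2R,5R,6S)-2-[4-(benzyloxy)-3-methoxyphenyl]-6-(3,4-dimethoxyphenyl)-3,7-dioxabicyclo[3.3.0]octan-1-ol | COc1cc([C@H]2OC[C@@H]3[C@@H](c4ccc(OC)c(OC)c4)OC[C@]23O)ccc1OCc1ccccc1 | intermediate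
16 | (1S,2R,5R,6S)-2-[4-(benzyloxy)-3-methoxyphenyl]-6-(3,4-dimethoxyphenyl)-3,7-dioxabicyclo[3.3.0]octan-1-yl acetate | COc1cc([C@H]2OC[C@@H]3[C@@H](c4ccc(OC)c(OC)c4)OC[C@]23OC(C)=O)ccc1OCc1ccccc1 | intermediate
17 | (1S,2R,5R,6S)-6-(3,4-dimethoxyphenyl)-2-(4-hydroxy-3-methoxyphenyl)-3,7-dioxabicyclo[3.3.0]octan-1-yl acetate (CNP0107105.1) | COc1cc([C@H]2OC[C@@H]3[C@@H](c4ccc(OC)c(OC)c4)OC[C@]23OC(C)=O)ccc1O | target

**Totals**

Total step count: 12.
Longest linear sequence: 11 steps (from 1 through steps 1, 2 and 4–12); step 3 prepares the second branch from 4.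

**Steps most likely to fail**

1. Step 10 (photocyclization). The excited cyclic ketone may fragment by α-cleavage, or be quenched by the electron-rich rings, faster than it abstracts the C2 hydrogen, so conversion to the bicycle may be poor. The fallback sets out from ketone 13 and returns at alcohol 15.
   - Wittig olefination of 13 with the ylide from [4-(benzyloxy)-3-methoxybenzyl]triphenylphosphonium bromide F1 (made from alcohol 1 and Ph3P·HBr; NaN(SiMe3)2, THF, −78 to 0 °C) would give the exocyclic benzylidene tetrahydrofuran F2 as an alkene mixture.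
   - Epoxidation with dimethyldioxirane in acetone at −20 °C, on the face of ring B away from the C5 side chain, would give the spiro-epoxide F3 with the C1 oxygen in the required orientation.
   - Catalytic camphorsulfonic acid in wet CH2Cl2 would then open the electron-rich aryl epoxide at the benzylic carbon C2. The ether oxygen O3 captures the cation and sheds its arylmethyl group to water (debenzylative cycloetherification), closing ring A and giving 15, with the exo aryl group at C2 set thermodynamically under the same acid.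

2. Step 4 (alkylation with the chloromethyl ether). The labile α-chloro ether may decompose or alkylate the alkoxide oxygen instead of the enolate carbon, and the chelate control may be eroded. The fallback sets out from hydroxy ester 5 and returns at compound 7.
   - The same dianion 6 would be trapped at −78 °C with gaseous formaldehyde (cracked paraformaldehyde), again anti, to give ethyl (2R,3S)-3-(3,4-dimethoxyphenyl)-3-hydroxy-2-(hydroxymethyl)propanoate F4.
   - The primary hydroxyl of F4 would then be etherified selectively with 4-(benzyloxy)-3-methoxybenzyl bromide F5 (from 1 with PBr3) and Ag2O in CH2Cl2 to give 7.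

3. Step 9 (carbenoid O–H insertion). The carbenoid may be diverted into cycloaddition with the neighbouring veratryl ring or into ylide formation at the ether oxygen O3 instead of inserting into the O–H bond. The fallback sets out from compound 7, bypasses 8–12, and returns at ketone 13; ring B is closed by C–C bond formation instead.
   - Rh2(OAc)4-catalysed intermolecular O–H insertion of allyl diazoacetate into the carbinol of 7 would give the diester ethyl (2R,3S)-3-[2-(allyloxy)-2-oxoethoxy]-2-({[4-(benzyloxy)-3-methoxybenzyl]oxy}methyl)-3-(3,4-dimethoxyphenyl)propanoate F6.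
   - Dieckmann condensation (LiN(SiMe3)2, THF, −78 to 0 °C; the glycolate α-carbon onto the ethyl ester) would give allyl 4-({[4-(benzyloxy)-3-methoxybenzyl]oxy}methyl)-5-(3,4-dimethoxyphenyl)-3-oxotetrahydrofuran-2-carboxylate F7.
   - Pd(PPh3)4 and morpholine in THF at rt would remove the allyl group and decarboxylate to ketone 13 under neutral conditions.

**Further compounds**

F1 | step 10 | [4-(benzyloxy)-3-methoxybenzyl]triphenylphosphonium bromide | COc1cc(C[P+](c2ccccc2)(c2ccccc2)c2ccccc2)ccc1OCc1ccccc1.[Br-]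
F2 | step 10 | exocyclic benzylidene tetrahydrofuran (C1=C2 alkene, geometry unassigned; C5 and C6 as in 13) | COc1cc(COC[C@@H]2[C@@H](c3ccc(OC)c(OC)c3)OCC2=Cc2ccc(OCc3ccccc3)c(OC)c2)ccc1OCc1ccccc1
F3 | step 10 | spiro-epoxide of F2 (C1 oxygen anti to the C5 side chain; C2 unassigned) | COc1cc(COC[C@@H]2[C@@H](c3ccc(OC)c(OC)c3)OC[C@@]24OC4c2ccc(OCc3ccccc3)c(OC)c2)ccc1OCc1ccccc1
F4 | step 4 | ethyl (2R,3S)-3-(3,4-dimethoxyphenyl)-3-hydroxy-2-(hydroxymethyl)propanoate | OC[C@@H](C(=O)OCC)[C@@H](c1ccc(OC)c(OC)c1)O
F5 | step 4 | 4-(benzyloxy)-3-methoxybenzyl bromide | COc1cc(CBr)ccc1OCc1ccccc1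
F6 | step 9 | ethyl (2R,3S)-3-[2-(allyloxy)-2-oxoethoxy]-2-({[4-(benzyloxy)-3-methoxybenzyl]oxy}methyl)-3-(3,4-dimethoxyphenyl)propanoate | COc1cc(COC[C@@H](C(=O)OCC)[C@@H](c2ccc(OC)c(OC)c2)OCC(=O)OCC=C)ccc1OCc1ccccc1
F7 | step 9 | allyl 4-({[4-(benzyloxy)-3-methoxybenzyl]oxy}methyl)-5-(3,4-dimethoxyphenyl)-3-oxotetrahydrofuran-2-carboxylate | COc1cc(COC[C@@H]2[C@@H](c3ccc(OC)c(OC)c3)OC(C(=O)OCC=C)C2=O)ccc1OCc1ccccc1
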